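The rate constants are those of an exercise.

You have to decide which set-up to run if you want the most intermediate in the last sample.

all flasks: catalyst 0.27 mol%

| flask | substrate | time | remark |
|---|---|---|---|
| alder | 0.17 M (fed, over 4.80 min) | 6.0 min | all but substrate at the start; substrate goes in evenly over 4.80 min, the run ends at 6.0 min |
| elm | 0.17 M |  | a single well-mixed tank run continuously and read at steady state, 6.0 min in it on average |
| larch | 0.17 M | 6.0 min | a closed flask charged with all of it at once and left for 6.0 min |

    substrate → intermediate (k1 = 0.62 /min)
    catalyst + intermediate → catalyst + target (k2 = 1000 /M/min)
    intermediate → decomposed reagent (k3 = 0.0092 /min)

1. the set-up with the highest amount of intermediate at the outlet or at the end, in percent of the substrate put in ("none" if the first two lie within 2 percentage points) (alder / elm / larch / none)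
2. amount of intermediate at the outlet or at the end, in percent of the substrate put in, alder
3. amount of intermediate at the outlet or at the end, in percent of the substrate put in, elm
4. amount of intermediate at the outlet or at the end, in percent of the substrate put in, larch

- the stated concentrations are those of everything mixed, before any reaction; amounts are the same in each set-up
- the feed brings no volume worth counting
- run time (alder): 6.0 min

Each turnover returns the catalyst, so it stands at 4.59 × 10⁻⁴ M, and the intermediate is lost by a pseudo-first-order constant, the clearing constant: the catalyst concentration times the constant of the second step, plus the constant of the third, or 0.468 /min. It is smaller than the forming constant 0.62 /min, and I reckon the amount left from the two constants and the age of the material. With f the forming constant, c the clearing constant and t the age, the fraction left as intermediate is f/(c−f) × (exp(−f t) − exp(−c t)).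

For larch, I take the age as 6.0 min and get 14.7%. For alder, the substrate enters on average at half the dosing time, so the age is 3.60 min, which gives 31.9%. For elm, the converted share f t/(1 + f t), divided by 1 + c t, gives 20.7%.

The forecast chose alder, with 30.8% for alder, 20.7% for elm and 14.7% for larch, arguing that “The fed run has the youngest material”. Its alder figure lies below mine.

The simulation gives alder: alder 30.8%, elm 20.7%, larch 14.7%. The forecast stands, and alder leads elm by 10 percentage points against a margin of 2 points. At the end, alder still holds 15.2% of its substrate, larch 2.42%. Run elm at 3 times the residence time and the clearing constant gives 9.73%; the simulation gives 9.73%.

A neighbour of alder with 0.068 mol% of catalyst has a smaller clearing constant, 0.125 /min, and the same age gives 66.5%. The simulation gives 62.1%.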